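Everything rests on cutting ring B (the dihydrofuran ring) at C3a–C3 and O1–C2. C3 is a benzylic carbinol and C2 sits between O1 and the oxygenated side-chain carbon C1', so the run C3–C2–C1' is the imprint of a 2,3-epoxy aldehyde. The precursors are a 2-bromophenol carrying a silyl-protected (R)-1-hydroxyethyl group para to the hydroxyl, and (S)-3,3-dimethyloxirane-2-carbaldehyde. The derived ortho-lithiated phenoxide adds to the aldehyde, and on warming the phenoxide oxygen opens the epoxide at C2 with inversion: one operation makes both bonds, closes ring B and sets C3 cis to the C2 substituent. Acetylation, dehydration, angeloylation and late allylic oxidation complete the target.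

Key step: step 7

Remark on the chemistry: benzofuran numbering is used (O1, C2, C3, C3a, C7a; C1' is the side-chain carbon on C2); the target is 2R,3R (cis), side-chain carbinol R, angelate Z; the descriptor changes at the epoxide carbon (R alcohol, S aldehyde) and at C2 (S with the tertiary carbinol on C1', R with the alkene) come from priority changes only, and the (R)-epoxy alcohol calls for D-(−)-diethyl tartrate.

Step 1
Reactants: 1 3'-bromo-4'-hydroxyacetophenone
Product: 2 1-[3-bromo-4-(tert-butyldimethylsilyloxy)phenyl]ethan-1-one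
Conditions: TBSCl, imidazole, DMF, 23 °C
Reagents that add atoms: tert-butyldimethylsilyl chloride, CC(C)(C)[Si](C)(C)Cl
Why: Imidazole-promoted silyl ether formation masks the acidic phenol, which would otherwise consume borane and lower the selectivity of the ketone reduction that follows.

Step 2
Reactants: 2 1-[3-bromo-4-(tert-butyldimethylsilyloxy)phenyl]ethan-1-one
Product: 3 (R)-1-[3-bromo-4-(tert-butyldimethylsilyloxy)phenyl]ethan-1-ol
Conditions: (S)-1-methyl-3,3-diphenyltetrahydro-1H,3H-pyrrolo[1,2-c][1,3,2]oxazaborole (10 mol%), BH3·SMe2, THF, −20 °C; MeOH quench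
Reagents that add atoms: none
Why: Corey–Bakshi–Shibata reduction, in which the (S)-oxazaborolidine binds borane and the ketone with the aryl group as the large substituent, so that hydride should reach the face that gives the (R)-carbinol and sets the side-chain stereocentre.

Step 3
Reactants: 3 (R)-1-[3-bromo-4-(tert-butyldimethylsilyloxy)phenyl]ethan-1-ol
Product: 4 (R)-[2-bromo-4-[1-(tert-butyldimethylsilyloxy)ethyl]phenoxy](tert-butyl)dimethylsilane
Conditions: TBSCl, imidazole, DMF, 23 °C
Reagents that add atoms: tert-butyldimethylsilyl chloride, CC(C)(C)[Si](C)(C)Cl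
Why: Silyl ether formation takes place at oxygen under non-acidic conditions, so the benzylic stereocentre is not touched.

Step 4
Reactants: 4 (R)-[2-bromo-4-[1-(tert-butyldimethylsilyloxy)ethyl]phenoxy](tert-butyl)dimethylsilane
Product: 5 (R)-2-bromo-4-[1-(tert-butyldimethylsilyloxy)ethyl]phenol
Conditions: K2CO3, MeOH, 0 °C; pH 7 buffer
Reagents that add atoms: none
Why: Selective base-mediated desilylation, since methoxide cleaves the aryl silyl ether (phenoxide as leaving group, helped by the ortho bromine) far faster than the alkyl silyl ether, while the cold, briefly basic medium and neutral quench protect the para-silyloxyethyl phenoxide.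

Step 5
Reactants: 6 prenol (3-methylbut-2-en-1-ol)
Product: 7 [(2R)-3,3-dimethyloxiran-2-yl]methanol
Conditions: Ti(OiPr)4 (5 mol%), D-(−)-diethyl tartrate (6 mol%), t-BuOOH (in isooctane), 4 Å molecular sieves, CH2Cl2, −20 °C; work-up without aqueous extraction, distillation
Reagents that add atoms: tert-butyl hydroperoxide, CC(C)(C)OO
Why: Sharpless asymmetric epoxidation, in which the Ti(OiPr)4–D-(−)-tartrate complex delivers oxygen to the alkene face that gives the (R)-epoxy alcohol and thereby sets the carbon that becomes C2.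

Step 6
Reactants: 7 [(2R)-3,3-dimethyloxiran-2-yl]methanol
Product: 8 (S)-3,3-dimethyloxirane-2-carbaldehyde
Conditions: (COCl)2, DMSO, CH2Cl2, −78 °C; Et3N, −78 to 0 °C; used as a dried, carefully concentrated solution
Reagents that add atoms: none
Why: Swern oxidation converts the primary alcohol into the aldehyde without touching the epoxide stereocentre, which has no readily enolisable hydrogen.

Step 7
Reactants: 5 (R)-2-bromo-4-[1-(tert-butyldimethylsilyloxy)ethyl]phenol; 8 (S)-3,3-dimethyloxirane-2-carbaldehyde
Product: 11 (2S,3R)-5-[(R)-1-(tert-butyldimethylsilyloxy)ethyl]-2-(2-hydroxypropan-2-yl)-2,3-dihydrobenzofuran-3-ol, via ortho-lithiated lithium phenoxide 9 (not isolated), via anti epoxy dialkoxide 10 (not isolated)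
Conditions: n-BuLi (1.05 equiv), THF, −78 °C; t-BuLi (2.1 equiv), −78 °C; 8 (1.3 equiv), −78 °C; then warm to 23–45 °C; aq. NH4Cl
Reagents that add atoms: none
Why: n-BuLi removes the phenol proton and t-BuLi exchanges the bromine to give 9, whose aryl carbon adds to the formyl group of 8 (C3a–C3 bond) to give 10; on warming, the phenoxide oxygen displaces the epoxide oxygen at C2 from the rear (O1–C2 bond), which leaves the tertiary alkoxide on C1'. Both events are known reaction types, the Felkin–Anh addition of aryllithiums to 2,3-epoxy aldehydes and the base-induced cyclisation of ortho-(2,3-epoxy-3-methylbutyl)phenols to 2-(2-hydroxypropan-2-yl)-2,3-dihydrobenzofurans, here run one after the other in one flask. Ring B closes in the 5-exo-tet mode at the secondary carbon C2, the usual course under basic conditions, in preference to 6-endo attack at the tertiary carbon C1' that would give a chroman. The new stereocentre C3 is controlled by the epoxide stereocentre of 8: with the epoxide C–O bond anti to the incoming aryl group (Felkin–Anh polar model) and the methyl group cis to the formyl group disfavouring the competing rotamer, the anti epoxy alkoxide with (R)-C3 should form, and inversion at C2 turns this anti relationship into the cis-2,3 arrangement. The step needs this facial selectivity, clean inversion at C2 and no epoxide migration to the C3 alkoxide; the trisubstituted epoxide should secure the first, the backside geometry of the five-membered closure the second, and the tightly bound lithium counter-ion in THF the third. The benzylic silyl ether is inert to both organolithium reagents at −78 °C, and material from the minor enantiomer of 8 is a diastereomer that chromatography should remove.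

Step 8
Reactants: 11 (2S,3R)-5-[(R)-1-(tert-butyldimethylsilyloxy)ethyl]-2-(2-hydroxypropan-2-yl)-2,3-dihydrobenzofuran-3-ol
Product: 12 (2S,3R)-5-[(R)-1-(tert-butyldimethylsilyloxy)ethyl]-2-(2-hydroxypropan-2-yl)-2,3-dihydrobenzofuran-3-yl acetate
Conditions: Ac2O (1.3 equiv), pyridine, 4-(dimethylamino)pyridine (DMAP, 5 mol%), CH2Cl2, 0 °C
Reagents that add atoms: acetic anhydride, CC(=O)OC(C)=O
Why: Chemoselective DMAP-catalysed acylation takes the secondary benzylic C3 hydroxyl and leaves the hindered tertiary C1' hydroxyl free, with no stereocentre involved.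

Step 9
Reactants: 12 (2S,3R)-5-[(R)-1-(tert-butyldimethylsilyloxy)ethyl]-2-(2-hydroxypropan-2-yl)-2,3-dihydrobenzofuran-3-yl acetate
Product: 13 (2R,3R)-5-[(R)-1-(tert-butyldimethylsilyloxy)ethyl]-2-(prop-1-en-2-yl)-2,3-dihydrobenzofuran-3-yl acetate
Conditions: methyl N-(triethylammoniosulfonyl)carbamate (Burgess reagent), toluene, 50 °C
Reagents that add atoms: none
Why: Burgess dehydration of the tertiary alcohol through its sulfamate ester (syn elimination) should take a hydrogen from one of the two methyl groups and not the hindered C2–H, which is deactivated by O1 and the C3 acetoxy group, so the isopropenyl group forms under nearly neutral conditions that spare the acetate.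

Step 10
Reactants: 13 (2R,3R)-5-[(R)-1-(tert-butyldimethylsilyloxy)ethyl]-2-(prop-1-en-2-yl)-2,3-dihydrobenzofuran-3-yl acetate
Product: 14 (2R,3R)-5-[(R)-1-hydroxyethyl]-2-(prop-1-en-2-yl)-2,3-dihydrobenzofuran-3-yl acetate
Conditions: HF·pyridine, pyridine, THF, 0 to 23 °C
Reagents that add atoms: none
Why: Fluoride-mediated desilylation attacks silicon, so the benzylic C–O bond and its (R) configuration are kept, and the buffered, weakly acidic medium avoids the base-induced loss of acetic acid from C3 that would aromatise ring B.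

Step 11
Reactants: 14 (2R,3R)-5-[(R)-1-hydroxyethyl]-2-(prop-1-en-2-yl)-2,3-dihydrobenzofuran-3-yl acetate; 15 angelic acid [(Z)-2-methylbut-2-enoic acid]
Product: 17 (R)-1-[(2R,3R)-3-acetoxy-2-(prop-1-en-2-yl)-2,3-dihydrobenzofuran-5-yl]ethyl (Z)-2-methylbut-2-enoate, via angelic 2,4,6-trichlorobenzoic anhydride 16 (not isolated)
Conditions: 15 (3 equiv), 2,4,6-trichlorobenzoyl chloride, Et3N, toluene, 23 °C; then 14, 75 °C, no DMAP
Reagents that add atoms: none
Why: Yamaguchi esterification through the preformed mixed anhydride 16, run hot in toluene without a nucleophilic catalyst, acylates the alcohol at oxygen (retention at the carbinol carbon) and should avoid the Z to E isomerisation of the angeloyl group that nucleophilic amines cause.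

Step 12
Reactants: 17 (R)-1-[(2R,3R)-3-acetoxy-2-(prop-1-en-2-yl)-2,3-dihydrobenzofuran-5-yl]ethyl (Z)-2-methylbut-2-enoate
Product: 18 (R)-1-[(2R,3R)-3-acetoxy-2-(3-hydroxyprop-1-en-2-yl)-2,3-dihydrobenzofuran-5-yl]ethyl (Z)-2-methylbut-2-enoate
Conditions: SeO2 (0.5 equiv), t-BuOOH (in decane), CH2Cl2, 23 °C
Reagents that add atoms: selenium dioxide, O=[Se]=O (oxygen donor); tert-butyl hydroperoxide, CC(C)(C)OO (terminal oxidant that restores SeO2)
Why: Riley allylic oxidation by an ene reaction and [2,3]-sigmatropic shift should hydroxylate the methyl group of the 1,1-disubstituted alkene, the electron-poor angelate double bond being far less reactive; any enal already formed here converges in step 13.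

Step 13
Reactants: 18 (R)-1-[(2R,3R)-3-acetoxy-2-(3-hydroxyprop-1-en-2-yl)-2,3-dihydrobenzofuran-5-yl]ethyl (Z)-2-methylbut-2-enoate
Product: 19 (R)-1-[(2R,3R)-3-acetoxy-2-(3-oxoprop-1-en-2-yl)-2,3-dihydrobenzofuran-5-yl]ethyl (Z)-2-methylbut-2-enoate (CNP0294391.3)
Conditions: activated MnO2 (excess), CH2Cl2, 23 °C
Reagents that add atoms: none
Why: MnO2 oxidation of the primary allylic alcohol to the enal is neutral and selective, so both esters, the Z double bond and the three stereocentres are left as they are and the sensitive enal appears only in the last step.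

Compound list
1 | 3'-bromo-4'-hydroxyacetophenone | CC(=O)c1ccc(O)c(Br)c1 | starting material
2 | 1-[3-bromo-4-(tert-butyldimethylsilyloxy)phenyl]ethan-1-one | CC(=O)c1ccc(O[Si](C)(C)C(C)(C)C)c(Br)c1 | intermediate
3 | (R)-1-[3-bromo-4-(tert-butyldimethylsilyloxy)phenyl]ethan-1-ol | CC(C)(C)[Si](C)(C)Oc1ccc([C@@H](C)O)cc1Br | intermediate
4 | (R)-[2-bromo-4-[1-(tert-butyldimethylsilyloxy)ethyl]phenoxy](tert-butyl)dimethylsilane | CC(C)(C)[Si](C)(C)Oc1ccc([C@@H](C)O[Si](C)(C)C(C)(C)C)cc1Br | intermediate
5 | (R)-2-bromo-4-[1-(tert-butyldimethylsilyloxy)ethyl]phenol | Oc1ccc([C@@H](C)O[Si](C)(C)C(C)(C)C)cc1Br | intermediate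
6 | prenol (3-methylbut-2-en-1-ol) | CC(C)=CCO | starting material
7 | [(2R)-3,3-dimethyloxiran-2-yl]methanol | CC1(C)O[C@@H]1CO | intermediate
8 | (S)-3,3-dimethyloxirane-2-carbaldehyde | CC1(C)O[C@@H]1C=O | intermediate
9 | lithium 4-[(R)-1-(tert-butyldimethylsilyloxy)ethyl]-2-lithiophenolate | [Li]Oc1ccc([C@@H](C)O[Si](C)(C)C(C)(C)C)cc1[Li] | intermediate
10 | dilithium (R)-{5-[(R)-1-(tert-butyldimethylsilyloxy)ethyl]-2-oxidophenyl}[(R)-3,3-dimethyloxiran-2-yl]methanolate | [Li]Oc1ccc([C@@H](C)O[Si](C)(C)C(C)(C)C)cc1[C@@H](O[Li])[C@H]2OC2(C)C | intermediate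
11 | (2S,3R)-5-[(R)-1-(tert-butyldimethylsilyloxy)ethyl]-2-(2-hydroxypropan-2-yl)-2,3-dihydrobenzofuran-3-ol | CC(C)(O)[C@H]1Oc2ccc([C@@H](C)O[Si](C)(C)C(C)(C)C)cc2[C@H]1O | intermediate
12 | (2S,3R)-5-[(R)-1-(tert-butyldimethylsilyloxy)ethyl]-2-(2-hydroxypropan-2-yl)-2,3-dihydrobenzofuran-3-yl acetate | CC(C)(O)[C@H]1Oc2ccc([C@@H](C)O[Si](C)(C)C(C)(C)C)cc2[C@H]1OC(C)=O | intermediate
13 | (2R,3R)-5-[(R)-1-(tert-butyldimethylsilyloxy)ethyl]-2-(prop-1-en-2-yl)-2,3-dihydrobenzofuran-3-yl acetate | C=C(C)[C@H]1Oc2ccc([C@@H](C)O[Si](C)(C)C(C)(C)C)cc2[C@H]1OC(C)=O | intermediate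
14 | (2R,3R)-5-[(R)-1-hydroxyethyl]-2-(prop-1-en-2-yl)-2,3-dihydrobenzofuran-3-yl acetate | C=C(C)[C@H]1Oc2ccc([C@@H](C)O)cc2[C@H]1OC(C)=O | intermediate
15 | angelic acid [(Z)-2-methylbut-2-enoic acid] | C/C=C(/C)C(=O)O | starting material
16 | (Z)-2-methylbut-2-enoic 2,4,6-trichlorobenzoic anhydride | C/C=C(/C)C(=O)OC(=O)c1c(Cl)cc(Cl)cc1Cl | intermediate
17 | (R)-1-[(2R,3R)-3-acetoxy-2-(prop-1-en-2-yl)-2,3-dihydrobenzofuran-5-yl]ethyl (Z)-2-methylbut-2-enoate | C=C(C)[C@H]1Oc2ccc([C@@H](C)OC(=O)/C(C)=C\C)cc2[C@H]1OC(C)=O | intermediate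
18 | (R)-1-[(2R,3R)-3-acetoxy-2-(3-hydroxyprop-1-en-2-yl)-2,3-dihydrobenzofuran-5-yl]ethyl (Z)-2-methylbut-2-enoate | C=C(CO)[C@H]1Oc2ccc([C@@H](C)OC(=O)/C(C)=C\C)cc2[C@H]1OC(C)=O | intermediate
19 | (R)-1-[(2R,3R)-3-acetoxy-2-(3-oxoprop-1-en-2-yl)-2,3-dihydrobenzofuran-5-yl]ethyl (Z)-2-methylbut-2-enoate | C=C(C=O)[C@H]1Oc2ccc([C@@H](C)OC(=O)/C(C)=C\C)cc2[C@H]1OC(C)=O | target

Total step count: 13. Longest linear sequence: 11 steps (steps 1–4, then 7–13); steps 5 and 6 make the second fragment.

Steps most likely to fail

Step 7. Facial discrimination in the addition of the aryllithium to the epoxy aldehyde may be insufficient, which would place the C3 hydroxyl trans to the C2 substituent in part of the material. The fallback sets out from 5 and 8 and comes back at 11. The addition and cyclisation are run as before without regard to the facial outcome. This gives 11 together with its C3 epimer, (2S,3S)-5-[(R)-1-(tert-butyldimethylsilyloxy)ethyl]-2-(2-hydroxypropan-2-yl)-2,3-dihydrobenzofuran-3-ol F1. The mixture is oxidised at the benzylic carbinol (MnO2, CH2Cl2, 23 °C) to the single ketone (R)-5-[(R)-1-(tert-butyldimethylsilyloxy)ethyl]-2-(2-hydroxypropan-2-yl)benzofuran-3(2H)-one F2, which is kept cold and neutral to protect C2. Luche reduction (NaBH4, CeCl3·7H2O, MeOH, −78 °C) should then deliver hydride to the carbonyl face opposite the C2 substituent and return the cis diol 11. Control of C3 thus moves from the carbon–carbon bond formation to a substrate-controlled ketone reduction.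

Step 12. The ene step may abstract the hydrogen on C2 in place of a methyl hydrogen, or the inductively deactivated alkene may react so slowly that over-oxidation and acid-induced damage to the benzylic esters compete. The fallback sets out from 17 and comes back at the target 19, replacing steps 12 and 13. Ene-type chlorination with hypochlorous acid (NaOCl, CeCl3·7H2O, CH2Cl2/H2O, 0 °C) is fast and is expected to lose the proton from the methyl group. It should give the allylic chloride (R)-1-[(2R,3R)-3-acetoxy-2-(3-chloroprop-1-en-2-yl)-2,3-dihydrobenzofuran-5-yl]ethyl (Z)-2-methylbut-2-enoate F3. A Kornblum-type oxidation of this primary allylic chloride with trimethylamine N-oxide (DMSO, 23 °C), by displacement at carbon and then elimination across the O–N bond, should give the enal 19 directly.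

Step 11. The angeloyl unit may isomerise from Z to E during activation, or acylation of the secondary benzylic alcohol by the hindered mixed anhydride may stall. The fallback sets out from 14 and comes back at 17. Alcohol 14 is esterified with 2-[bis(2,2,2-trifluoroethoxy)phosphoryl]propanoic acid (N-(3-dimethylaminopropyl)-N'-ethylcarbodiimide hydrochloride, DMAP, CH2Cl2, 23 °C), an acid with no double bond to isomerise. This gives (R)-1-[(2R,3R)-3-acetoxy-2-(prop-1-en-2-yl)-2,3-dihydrobenzofuran-5-yl]ethyl 2-[bis(2,2,2-trifluoroethoxy)phosphoryl]propanoate F4 as a mixture of epimers at the phosphonate carbon. Still–Gennari olefination with acetaldehyde (KN(SiMe3)2, 18-crown-6, THF, −78 °C) then builds the Z-trisubstituted double bond on the ester already in place and should return 17.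

Further compounds
F1 | step 7 | (2S,3S)-5-[(R)-1-(tert-butyldimethylsilyloxy)ethyl]-2-(2-hydroxypropan-2-yl)-2,3-dihydrobenzofuran-3-ol | CC(C)(O)[C@H]1Oc2ccc([C@@H](C)O[Si](C)(C)C(C)(C)C)cc2[C@@H]1O
F2 | step 7 | (R)-5-[(R)-1-(tert-butyldimethylsilyloxy)ethyl]-2-(2-hydroxypropan-2-yl)benzofuran-3(2H)-one | CC(C)(O)[C@H]1Oc2ccc([C@@H](C)O[Si](C)(C)C(C)(C)C)cc2C1=O
F3 | step 12 | (R)-1-[(2R,3R)-3-acetoxy-2-(3-chloroprop-1-en-2-yl)-2,3-dihydrobenzofuran-5-yl]ethyl (Z)-2-methylbut-2-enoate | C=C(CCl)[C@H]1Oc2ccc([C@@H](C)OC(=O)/C(C)=C\C)cc2[C@H]1OC(C)=O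
F4 | step 11 | (R)-1-[(2R,3R)-3-acetoxy-2-(prop-1-en-2-yl)-2,3-dihydrobenzofuran-5-yl]ethyl 2-[bis(2,2,2-trifluoroethoxy)phosphoryl]propanoate | C=C(C)[C@H]1Oc2ccc([C@@H](C)OC(=O)C(C)P(=O)(OCC(F)(F)F)OCC(F)(F)F)cc2[C@H]1OC(C)=O
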